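You asked for a quick number, and your hunch is that target simply follows the partner charged, so we begin at late times and ask what can end a flask.

| flask | substrate | partner | capture agent | free catalyst | time |
|---|---|---|---|---|---|
| winter | 0.082 M | 0.00300 M | 0.0820 M | 4.1 mM | 8.0 d |
| autumn | 0.082 M | 0.0100 M | 0.0820 M | 4.1 mM | 8.0 d |
| spring | 0.082 M | 0.0250 M | 0.0820 M | 4.1 mM | 8.0 d |
| dawn | 0.082 M | 0.0800 M | 0.0820 M | 4.1 mM | 8.0 d |

    partner + free catalyst ⇌ catalyst intermediate A (K1 = 3.0 M⁻¹, k1 = 0.075 M⁻¹ s⁻¹)
    catalyst intermediate A → catalyst intermediate B (k2 = 3.1 × 10⁻⁴ s⁻¹)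
    substrate + catalyst intermediate B ⇌ catalyst intermediate C (K3 = 250 M⁻¹, k3 = 0.010 M⁻¹ s⁻¹)
    catalyst intermediate C → free catalyst + target (k4 = 1.0 × 10⁻⁴ s⁻¹)
    catalyst intermediate A + capture agent → trapped intermediate (k5 = 0.0013 M⁻¹ s⁻¹)
    partner → decomposed reagent (k6 = 2.3 × 10⁻⁶ s⁻¹)

* amount of target at the end, in percent of the substrate charged for winter, autumn, spring, dawn, in this order
* how the row runs (hardly changes / falls all the way / falls, then rises / rises, then falls / rises all the way)

We follow one molecule of catalyst intermediate A. Its way back to partner and free catalyst, at 0.0250 s⁻¹, is much faster than its forward exits, but it changes nothing, so the molecule comes back to the same fork: step 2 at 3.1 × 10⁻⁴ s⁻¹, or capture at 1.07 × 10⁻⁴ s⁻¹. That capture rate is pseudo-first-order, because capture agent is charged at 20.0 times the catalyst. The ratio of the two is 2.91: the rounds made per trapping, that is, the target formed for each trapped intermediate. With capture agent held at its charge, this estimate lets the catalyst charge make about 11.9 mM of target, or 14.5 % of the substrate.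

Partner has a fork of its own. At the start, with the catalyst all free, a fraction K1[free catalyst] of it sits as catalyst intermediate A and leaves at 4.17 × 10⁻⁴ s⁻¹, so partner is used at 5.12 × 10⁻⁶ s⁻¹ against decomposition at 2.3 × 10⁻⁶ s⁻¹. It reaches the catalyst with a chance of 69.0 %, and then goes on with a chance of 74.4 %, which gives 0.514 target per partner.

In winter that makes 1.54 mM, less than the catalyst allows, so partner is the limiting reagent there. We commit to 1.88 %, a little high, since free catalyst falls as the run goes on. In dawn the same chance would give 41.1 mM, more than the catalyst allows, so we commit to 14.5 % there and to a rise between the two. We give no figure for autumn or spring.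

The forecast, slightly below our figures at both ends, gave 1.8 %, 5.5 %, 10.9 % and 14.2 %, and rises all the way, holding that “the catalyst can make only about three turnovers”.

The flasks give 1.80 %, 5.53 %, 10.9 % and 14.7 %, and the row rises all the way. In dawn, after 8.00 d, nearly all of the catalyst stands as trapped intermediate, and the target read per trapped intermediate is 2.98, beside the 2.91 expected from step 2 at 3.1 × 10⁻⁴ s⁻¹ against capture at 1.07 × 10⁻⁴ s⁻¹. In winter, where 87.6 % of the catalyst is still free and 0.948 % of the partner is left, the same reading, on 12.4 % of the catalyst trapped, is 2.91.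

(The numbers of this flask stand for no real mixture.)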